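**Plan**

- Retrosynthesis cuts, in order: the biaryl bond between chromone C3 and chromene C6 (Suzuki–Miyaura); in the pyran ring the aryl ether bond O1–C8a together with C3=C4 (one-flask annulation); in the chromone the O1–C2 bond and C2 itself (enaminone iodocyclisation).
- Forward, ring B fragment: the dimethylpyran ring is annulated onto 2-fluoro-3-methoxybenzaldehyde, then the only unhindered aromatic C–H (C6) is borylated.
- Enabling feature: on the benzene ring the aldehyde carbon (future C4) and the C–F carbon (future C8a) are ortho, a 1,3-dielectrophile that matches the O1–C2–C3 unit released from strained 2,2-dimethyloxirane. The gem-dimethyl C2 makes O1 a tertiary alkoxide that can only cyclise, and the fluorine is flanked by OMe (C8) and C4a.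
- Forward, rings A and C: 3-iodochromone from 2,4-dihydroxyacetophenone with the 7-oxygen masked as a methoxymethyl ether; then union of the fragments and acetal removal.
- Stereochemistry: the target has no stereocentre. The carbinol centre formed in passing at C4 is racemic and is erased by dehydration; the ring fixes C3=C4 as cis.

Key step: step 1

**Route**

Step 1
Reactants: 1 2-fluoro-3-methoxybenzaldehyde; 2 2,2-dimethyloxirane
Product: 6 8-methoxy-2,2-dimethyl-2H-chromene, via lithium 1-lithio-2-methylpropan-2-olate 3 (not isolated), via dilithium 1-(2-fluoro-3-methoxyphenyl)-3-methylbutane-1,3-diolate 4 (not isolated), via lithium 8-methoxy-2,2-dimethylchroman-4-olate 5 (not isolated)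
Conditions: 2, Li powder, 4,4'-di-tert-butylbiphenyl (5 mol %), THF, −78 °C, cannula filtration from excess Li; 1, −78 to 0 °C; DMPU, 90 °C (sealed); TsOH·H2O (3 equiv), 60 °C
Reagents that add atoms: none
Why: Proposed new method: arene-catalysed reductive lithiation cleaves the strained, less substituted C–O bond of oxirane 2 to the β-oxido alkyllithium 3, whose carbanion (future C3) adds to the aldehyde carbon (C4) of 1 to give diolate 4; on heating in DMPU the tertiary alkoxide O1 should displace fluoride at C8a by intramolecular addition–elimination (SNAr, helped by precipitation of LiF and the gem-dimethyl effect), and acid then dehydrates the benzylic carbinol from 5 by E1 through a cation stabilised by the ortho ring oxygen. The closest known reaction types are the addition of epoxide-derived β-oxido organolithiums to aldehydes to give 1,3-diols and the alkoxide SNAr cyclisation of 3-(2-fluoroaryl)propan-1-ols to chromans; new is their merger in one flask into a (3+3) annulation on a fluoroarene that has no activating group once the aldehyde is consumed. The pyran ring closes in the 6-exo-trig mode at C8a. The product has no stereocentre: C4 in 4 and 5 is racemic and is erased by the dehydration, and the ring fixes the cis geometry of C3=C4. The step needs chemoselectivity between the two alkoxides and regioselectivity in the elimination: only the tertiary alkoxide can reach C8a through a six-membered transition state (the benzylic one would need a four-membered ring), the fluorine has no ortho hydrogen so no aryne can form, and C4 has β-hydrogens only at C3.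

Step 2
Reactants: 6 8-methoxy-2,2-dimethyl-2H-chromene
Product: 7 2-(8-methoxy-2,2-dimethyl-2H-chromen-6-yl)-4,4,5,5-tetramethyl-1,3,2-dioxaborolane
Conditions: B2pin2 (1.0 equiv), [Ir(OMe)(cod)]2 (1.5 mol %), 4,4'-di-tert-butyl-2,2'-bipyridine (3 mol %), THF, 60 °C
Reagents that add atoms: bis(pinacolato)diboron, CC1(C)OB(OC1(C)C)B1OC(C)(C)C(C)(C)O1
Why: Iridium-catalysed aromatic C–H borylation is sterically governed, and of the three aromatic C–H bonds only C6–H has no ortho substituent (C5–H lies next to the ring fusion, C7–H next to OMe), while the hindered alkene C–H bonds at C3 and C4 should react more slowly.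

Step 3
Reactants: 8 1-(2,4-dihydroxyphenyl)ethan-1-one
Product: 9 1-[2-hydroxy-4-(methoxymethoxy)phenyl]ethan-1-one
Conditions: MOMCl (1.05 equiv), K2CO3, acetone, 0 °C to rt
Reagents that add atoms: chloromethyl methyl ether, COCCl
Why: Williamson-type O-alkylation should occur only at the free 4-OH, because the 2-OH is tied up in a hydrogen bond to the ketone and is less nucleophilic.

Step 4
Reactants: 9 1-[2-hydroxy-4-(methoxymethoxy)phenyl]ethan-1-one
Product: 11 3-iodo-7-(methoxymethoxy)-4H-chromen-4-one, via (E)-3-(dimethylamino)-1-[2-hydroxy-4-(methoxymethoxy)phenyl]prop-2-en-1-one 10 (not isolated)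
Conditions: DMF-DMA, 95 °C; evaporation; I2, pyridine, CHCl3, rt
Reagents that add atoms: N,N-dimethylformamide dimethyl acetal, COC(OC)N(C)C; iodine, II
Why: Condensation of the methyl ketone with the amide acetal gives the enaminone, and iodine then triggers the enaminone iodocyclisation (α-iodination, attack of the phenol oxygen at the β-carbon, loss of dimethylamine) to the 3-iodochromone, with pyridine keeping the medium from cleaving the acetal.

Step 5
Reactants: 11 3-iodo-7-(methoxymethoxy)-4H-chromen-4-one; 7 2-(8-methoxy-2,2-dimethyl-2H-chromen-6-yl)-4,4,5,5-tetramethyl-1,3,2-dioxaborolane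
Product: 12 3-(8-methoxy-2,2-dimethyl-2H-chromen-6-yl)-7-(methoxymethoxy)-4H-chromen-4-one
Conditions: Pd(dppf)Cl2 (5 mol %), K2CO3, 1,4-dioxane/H2O (4:1), 80 °C
Reagents that add atoms: none
Why: Suzuki–Miyaura coupling should proceed readily because the C–I bond of the 3-iodochromone adds quickly to zerovalent palladium, and the mild carbonate base should spare the chromone ring, the acetal and the chromene.

Step 6
Reactants: 12 3-(8-methoxy-2,2-dimethyl-2H-chromen-6-yl)-7-(methoxymethoxy)-4H-chromen-4-one
Product: 13 7-hydroxy-3-(8-methoxy-2,2-dimethyl-2H-chromen-6-yl)-4H-chromen-4-one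
Conditions: HCl (3 M aq., catalytic to 2 equiv), MeOH/THF, 50 °C
Reagents that add atoms: none
Why: Acid-catalysed acetal exchange with methanol frees the 7-OH, and dilute acid at moderate temperature is expected to leave the conjugated chromene and the chromone untouched.

**Compound list**

1 | 2-fluoro-3-methoxybenzaldehyde | COc1cccc(C=O)c1F | starting material
2 | 2,2-dimethyloxirane | CC1(C)CO1 | starting material
3 | lithium 1-lithio-2-methylpropan-2-olate | [Li]CC(C)(C)O[Li] | intermediate
4 | dilithium 1-(2-fluoro-3-methoxyphenyl)-3-methylbutane-1,3-diolate (racemic) | COc1cccc(C(O[Li])CC(C)(C)O[Li])c1F | intermediate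
5 | lithium 8-methoxy-2,2-dimethylchroman-4-olate (racemic) | COc1cccc2C(O[Li])CC(C)(C)Oc12 | intermediate
6 | 8-methoxy-2,2-dimethyl-2H-chromene | COc1cccc2C=CC(C)(C)Oc12 | intermediate
7 | 2-(8-methoxy-2,2-dimethyl-2H-chromen-6-yl)-4,4,5,5-tetramethyl-1,3,2-dioxaborolane | COc1cc(B3OC(C)(C)C(C)(C)O3)cc2C=CC(C)(C)Oc12 | intermediate
8 | 1-(2,4-dihydroxyphenyl)ethan-1-one | CC(=O)c1ccc(O)cc1O | starting material
9 | 1-[2-hydroxy-4-(methoxymethoxy)phenyl]ethan-1-one | CC(=O)c1ccc(OCOC)cc1O | intermediate
10 | (E)-3-(dimethylamino)-1-[2-hydroxy-4-(methoxymethoxy)phenyl]prop-2-en-1-one | CN(C)/C=C/C(=O)c1ccc(OCOC)cc1O | intermediate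
11 | 3-iodo-7-(methoxymethoxy)-4H-chromen-4-one | COCOc1ccc2c(c1)occ(I)c2=O | intermediate
12 | 3-(8-methoxy-2,2-dimethyl-2H-chromen-6-yl)-7-(methoxymethoxy)-4H-chromen-4-one | COCOc1ccc2c(c1)occ(-c1cc(OC)c3OC(C)(C)C=Cc3c1)c2=O | intermediate
13 | 7-hydroxy-3-(8-methoxy-2,2-dimethyl-2H-chromen-6-yl)-4H-chromen-4-one | COc1cc(-c2coc3cc(O)ccc3c2=O)cc2c1OC(C)(C)C=C2 | target

**Step count and risks**

Total step count: 6. Longest linear sequence: 4 (steps 1, 2, 5, 6 or steps 3, 4, 5, 6).

Steps most likely to fail:

1. Step 1. The fluoride displacement may stall at the open-chain diolate because the ring is electron-rich and unactivated; the reagent may also β-eliminate on warming, or traces of arene radical anion may reduce the C–F bond. Fallback from 1, back at 6, by known stepwise chemistry: SNAr of the aldehyde-activated fluoride with potassium 2-methylbut-3-en-2-olate (2-methylbut-3-en-2-ol, KH, THF/DMF) should give 3-methoxy-2-[(2-methylbut-3-en-2-yl)oxy]benzaldehyde F1. Wittig methylenation (Ph3P=CH2, THF) should give 1-ethenyl-3-methoxy-2-[(2-methylbut-3-en-2-yl)oxy]benzene F2. Ring-closing metathesis with the second-generation Grubbs catalyst RuCl2(=CHPh)(H2IMes)(PCy3) in CH2Cl2 at 40 °C should then close C3=C4 with loss of ethene and rejoin the route at 6.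

2. Step 2. Borylation may also occur at the alkene C–H bonds or next to the substituents, and pinacolborane may hydroborate C3=C4. Fallback from 5, back at 7: step 1 is stopped before the acid stage by NH4Cl quench to give 8-methoxy-2,2-dimethylchroman-4-ol F3. With no alkene present, NBS in MeCN at 0 °C should brominate para to the ring oxygen to give 6-bromo-8-methoxy-2,2-dimethylchroman-4-ol F4. TsOH in toluene at 80 °C should dehydrate this to 6-bromo-8-methoxy-2,2-dimethyl-2H-chromene F5, and Miyaura borylation (B2pin2, Pd(dppf)Cl2, KOAc, 1,4-dioxane, 90 °C) rejoins the route at 7.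

3. Step 6. During acetal cleavage the acid may add methanol across the chromene double bond or dimerise it. Fallback from 11, ending at 13: the acetal is removed before the coupling (HCl, MeOH, 50 °C, no chromene present) to give 7-hydroxy-3-iodo-4H-chromen-4-one F6. Suzuki–Miyaura coupling of this free phenol with 7 (Pd(dppf)Cl2, K2CO3, 1,4-dioxane/H2O, 80 °C) should give 13 directly, so the chromene never meets acid.

**Further compounds**

F1 | step 1 | 3-methoxy-2-[(2-methylbut-3-en-2-yl)oxy]benzaldehyde | COc1cccc(C=O)c1OC(C)(C)C=C
F2 | step 1 | 1-ethenyl-3-methoxy-2-[(2-methylbut-3-en-2-yl)oxy]benzene | COc1cccc(C=C)c1OC(C)(C)C=C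
F3 | step 2 | 8-methoxy-2,2-dimethylchroman-4-ol (racemic) | COc1cccc2C(O)CC(C)(C)Oc12
F4 | step 2 | 6-bromo-8-methoxy-2,2-dimethylchroman-4-ol (racemic) | COc1cc(Br)cc2C(O)CC(C)(C)Oc12
F5 | step 2 | 6-bromo-8-methoxy-2,2-dimethyl-2H-chromene | COc1cc(Br)cc2C=CC(C)(C)Oc12
F6 | step 6 | 7-hydroxy-3-iodo-4H-chromen-4-one | Oc1ccc2c(c1)occ(I)c2=O
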